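**Strategy.** Everything rests on opening the tetrahydroisoquinoline at N2–C1 and C1–C8a, so that the nitrogen ring is closed last, on a finished biaryl. A Pictet–Spengler reaction of an open-chain (S)-1-arylpropan-2-amine with acetaldehyde forms both bonds and the C1 stereocentre in one operation and ends at the target. It exploits C8a of the dimethoxybenzene ring, which is para to the C6 methoxy, ortho to the C8 methoxy and the only free position ortho to the aminopropyl chain, because C5 carries the naphthyl group; the C3 methyl and the peri C8 methoxy steer C1 to the 1,3-trans arrangement. The amine precursor is the product of a Suzuki coupling that joins the naphthalene to the benzene ring beforehand.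

Key step: step 10

Assumption: the structure defines C1 and C3 but not the sense of the C5–C1' biaryl axis, so the route controls the two carbon stereocentres and expects the axis as a pair of atropo-diastereomers, which should be separable by chromatography or crystallisation if only one is wanted.

**Step 1**
Reactants: 1 N,N-diethyl-2-methoxybenzamide; 2 3-bromo-2-methylprop-1-ene
Product: 5 N,N-diethyl-2-methoxy-6-(2-methylprop-2-en-1-yl)benzamide, via aryllithium 3 (not isolated), via arylmagnesium bromide 4 (not isolated)
Conditions: s-BuLi, TMEDA, THF, −78 °C; MgBr2·OEt2; then 2, −78 °C → rt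
Reagents that add atoms: none
Why: Directed ortho-metalation, in which the tertiary amide steers lithiation to C6, its only free ortho position, and the arylmagnesium species formed by transmetalation is allylated by the allylic bromide (SN2 and SN2' give the same product).

**Step 2**
Reactants: 5 N,N-diethyl-2-methoxy-6-(2-methylprop-2-en-1-yl)benzamide
Product: 7 8-methoxy-3-methylnaphthalen-1-ol, via naphthalenone 6 (not isolated)
Conditions: LDA (2.2 equiv), THF, −78 °C → rt; aq. NH4Cl
Reagents that add atoms: none
Why: Anionic ring annulation of an ortho-allylbenzamide (Snieckus naphthol synthesis), in which LDA removes the benzylic-allylic proton, the terminal carbon of the allyl anion acylates on the neighbouring amide in a six-membered closure with loss of diethylamide, and enolisation of ketone 6 aromatises the new ring.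

**Step 3**
Reactants: 7 8-methoxy-3-methylnaphthalen-1-ol
Product: 8 1,8-dimethoxy-3-methylnaphthalene
Conditions: NaH, MeI, DMF, 0 °C → rt
Reagents that add atoms: iodomethane CI
Why: Williamson ether synthesis, with the sodium naphthoxide methylated on oxygen in a dipolar aprotic solvent that breaks the peri hydrogen bond to the C8 methoxy group.

**Step 4**
Reactants: 8 1,8-dimethoxy-3-methylnaphthalene
Product: 9 1-bromo-4,5-dimethoxy-2-methylnaphthalene
Conditions: NBS (1.0 equiv), MeCN, −20 °C → 0 °C, dark
Reagents that add atoms: N-bromosuccinimide O=C1CCC(=O)N1Br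
Why: Electrophilic aromatic bromination at C4 of 8 (C1 of 9), an alpha position that is para to a methoxy group and ortho to the methyl group and therefore the most activated site, with one equivalent of NBS in a polar solvent favouring ionic monobromination.

**Step 5**
Reactants: 9 1-bromo-4,5-dimethoxy-2-methylnaphthalene
Product: 11 (4,5-dimethoxy-2-methylnaphthalen-1-yl)boronic acid, via naphthyllithium 10 (not isolated)
Conditions: n-BuLi, THF, −78 °C; B(OMe)3, −78 °C → rt; aq. HCl
Reagents that add atoms: trimethyl borate COB(OC)OC; water O
Why: Bromine–lithium exchange followed by borylation with trimethyl borate and acidic hydrolysis, the standard route to hindered arylboronic acids, which the two methyl ethers tolerate.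

**Step 6**
Reactants: 12 1-bromo-3,5-dimethoxybenzene; 13 tert-butyl (S)-2-methylaziridine-1-carboxylate
Product: 15 tert-butyl (S)-[1-(3,5-dimethoxyphenyl)propan-2-yl]carbamate, via aryl Grignard reagent 14 (not isolated)
Conditions: Mg, THF, reflux; then CuBr·SMe2 (10 mol %), 13, THF, −30 °C → 0 °C; aq. NH4Cl
Reagents that add atoms: none
Why: Copper-catalysed Grignard ring opening of an N-Boc aziridine by SN2 attack at the unsubstituted CH2, so the (S) stereocentre of 13 is not touched and becomes C3 of the target.

**Step 7**
Reactants: 15 tert-butyl (S)-[1-(3,5-dimethoxyphenyl)propan-2-yl]carbamate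
Product: 16 tert-butyl (S)-[1-(2-bromo-3,5-dimethoxyphenyl)propan-2-yl]carbamate
Conditions: NBS (1.0 equiv), MeCN, 0 °C
Reagents that add atoms: N-bromosuccinimide O=C1CCC(=O)N1Br
Why: Electrophilic aromatic bromination at the position para to one methoxy group and ortho to the other and to the side chain (C2 and C6 are equivalent), which is preferred over the more hindered C4 between the two methoxy groups, as with orcinol dimethyl ether.

**Step 8**
Reactants: 16 tert-butyl (S)-[1-(2-bromo-3,5-dimethoxyphenyl)propan-2-yl]carbamate; 11 (4,5-dimethoxy-2-methylnaphthalen-1-yl)boronic acid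
Product: 17 tert-butyl (S)-{1-[2-(4,5-dimethoxy-2-methylnaphthalen-1-yl)-3,5-dimethoxyphenyl]propan-2-yl}carbamate
Conditions: Pd(OAc)2 (5 mol %), SPhos (10 mol %), K3PO4, toluene/H2O, 100 °C
Reagents that add atoms: none
Why: Suzuki–Miyaura coupling with a bulky electron-rich dialkylbiarylphosphine, the ligand class developed for tri-ortho-substituted biaryls, which leaves the carbamate and the stereocentre untouched and should give the new axis as a mixture of atropo-diastereomers.

**Step 9**
Reactants: 17 tert-butyl (S)-{1-[2-(4,5-dimethoxy-2-methylnaphthalen-1-yl)-3,5-dimethoxyphenyl]propan-2-yl}carbamate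
Product: 18 (S)-1-[2-(4,5-dimethoxy-2-methylnaphthalen-1-yl)-3,5-dimethoxyphenyl]propan-2-amine
Conditions: HCl (4 M in 1,4-dioxane), rt; aq. NaOH
Reagents that add atoms: none
Why: Acidolysis of the tert-butyl carbamate with loss of 2-methylpropene and carbon dioxide, which does not affect the stereocentre, the aryl methyl ethers or the biaryl.

**Step 10**
Reactants: 18 (S)-1-[2-(4,5-dimethoxy-2-methylnaphthalen-1-yl)-3,5-dimethoxyphenyl]propan-2-amine; 19 acetaldehyde
Product: 21 (1S,3S)-5-(4,5-dimethoxy-2-methylnaphthalen-1-yl)-6,8-dimethoxy-1,3-dimethyl-1,2,3,4-tetrahydroisoquinoline, via imine 20 (not isolated)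
Conditions: MeCHO (1.5 equiv), MgSO4, CH2Cl2, 0 °C → rt; then TFA (2 equiv), 0 °C → rt; aq. NaHCO3
Reagents that add atoms: none
Why: Condensation of the primary amine with acetaldehyde gives imine 20, whose protonated iminium form is attacked by C8a of the dimethoxybenzene ring in a Mannich-type electrophilic aromatic substitution, and loss of the C8a proton restores aromaticity (Pictet–Spengler reaction, with the cyclisation of 1-(3,5-dialkoxyphenyl)propan-2-amines with acetaldehyde as the closest known case). The six-membered nitrogen ring closes in the 6-endo-trig mode, N2=C1 forming first and C1–C8a second. The new C1 stereocentre is controlled by the existing C3 centre: in the half-chair transition state the C3 methyl sits pseudo-equatorial and the C1 methyl is pushed pseudo-axial by peri strain with the C8 methoxy group, which should lead to the 1,3-trans (1S,3S) product. The step needs regioselectivity and diastereoselectivity. The first is secured because C8a is para to the C6 methoxy, ortho to the C8 methoxy and the only open position ortho to the side chain, while C5 carries the naphthyl group and the electron-rich naphthalene carbons could only be reached through a medium ring. The second rests on the substrate control just described.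

**Compound list**
1 | N,N-diethyl-2-methoxybenzamide | CCN(CC)C(=O)c1ccccc1OC | starting material
2 | 3-bromo-2-methylprop-1-ene | CC(=C)CBr | starting material
3 | [2-(diethylcarbamoyl)-3-methoxyphenyl]lithium | CCN(CC)C(=O)c1c([Li])cccc1OC | intermediate
4 | [2-(diethylcarbamoyl)-3-methoxyphenyl]magnesium bromide | CCN(CC)C(=O)c1c([Mg]Br)cccc1OC | intermediate
5 | N,N-diethyl-2-methoxy-6-(2-methylprop-2-en-1-yl)benzamide | CCN(CC)C(=O)c1c(CC(C)=C)cccc1OC | intermediate
6 | 8-methoxy-3-methylnaphthalen-1(2H)-one | COc1cccc2C=C(C)CC(=O)c12 | intermediate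
7 | 8-methoxy-3-methylnaphthalen-1-ol | COc1cccc2cc(C)cc(O)c12 | intermediate
8 | 1,8-dimethoxy-3-methylnaphthalene | COc1cccc2cc(C)cc(OC)c12 | intermediate
9 | 1-bromo-4,5-dimethoxy-2-methylnaphthalene | COc1cccc2c(Br)c(C)cc(OC)c12 | intermediate
10 | (4,5-dimethoxy-2-methylnaphthalen-1-yl)lithium | COc1cccc2c([Li])c(C)cc(OC)c12 | intermediate
11 | (4,5-dimethoxy-2-methylnaphthalen-1-yl)boronic acid | COc1cccc2c(B(O)O)c(C)cc(OC)c12 | intermediate
12 | 1-bromo-3,5-dimethoxybenzene | COc1cc(Br)cc(OC)c1 | starting material
13 | tert-butyl (S)-2-methylaziridine-1-carboxylate | C[C@H]1CN1C(=O)OC(C)(C)C | starting material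
14 | (3,5-dimethoxyphenyl)magnesium bromide | COc1cc(OC)cc([Mg]Br)c1 | intermediate
15 | tert-butyl (S)-[1-(3,5-dimethoxyphenyl)propan-2-yl]carbamate | COc1cc(OC)cc(C[C@H](C)NC(=O)OC(C)(C)C)c1 | intermediate
16 | tert-butyl (S)-[1-(2-bromo-3,5-dimethoxyphenyl)propan-2-yl]carbamate | COc1cc(OC)c(Br)c(C[C@H](C)NC(=O)OC(C)(C)C)c1 | intermediate
17 | tert-butyl (S)-{1-[2-(4,5-dimethoxy-2-methylnaphthalen-1-yl)-3,5-dimethoxyphenyl]propan-2-yl}carbamate | COc1cc(OC)c(-c2c(C)cc(OC)c3c(OC)cccc23)c(C[C@H](C)NC(=O)OC(C)(C)C)c1 | intermediate
18 | (S)-1-[2-(4,5-dimethoxy-2-methylnaphthalen-1-yl)-3,5-dimethoxyphenyl]propan-2-amine | COc1cc(OC)c(-c2c(C)cc(OC)c3c(OC)cccc23)c(C[C@H](C)N)c1 | intermediate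
19 | acetaldehyde | CC=O | starting material
20 | (S)-N-ethylidene-1-[2-(4,5-dimethoxy-2-methylnaphthalen-1-yl)-3,5-dimethoxyphenyl]propan-2-amine | COc1cc(OC)c(-c2c(C)cc(OC)c3c(OC)cccc23)c(C[C@H](C)N=CC)c1 | intermediate
21 | (1S,3S)-5-(4,5-dimethoxy-2-methylnaphthalen-1-yl)-6,8-dimethoxy-1,3-dimethyl-1,2,3,4-tetrahydroisoquinoline | COc1cc(OC)c2c(c1-c1c(C)cc(OC)c3c(OC)cccc13)C[C@H](C)N[C@H]2C | target

**Step count.** Total: 10 steps. Longest linear sequence: 8 steps (steps 1, 2, 3, 4, 5, 8, 9, 10).

**Steps most likely to fail**

Step 8. Transmetalation and reductive elimination may be slow at a palladium centre flanked by three ortho substituents, so that protodeboronation of the electron-rich boronic acid consumes the nucleophile before coupling. The fallback moves the biaryl bond formation ahead of the side chain and onto a more reactive, less encumbered halide. It sets out from 12, which should be iodinated ortho to bromine and para to a methoxy group (NIS, cat. TFA, MeCN) to give 1-bromo-2-iodo-3,5-dimethoxybenzene F1. Chemoselective Suzuki coupling of 11 at the carbon–iodine bond (Pd(PPh3)4, Na2CO3, DME/H2O, 80 °C) should then give 1-(2-bromo-4,6-dimethoxyphenyl)-4,5-dimethoxy-2-methylnaphthalene F2. Bromine–lithium exchange (n-BuLi, THF, −78 °C), transmetalation with MgBr2·OEt2 and CuBr·SMe2-catalysed opening of aziridine 13 would come back to the route at 17.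

Step 10. The 1,3-induction may be too weak, giving a mixture of C1 epimers, or iminium formation may stall with aldehyde self-condensation. The fallback separates ring closure from the setting of C1. It sets out from 18, which is acetylated (Ac2O, Et3N, CH2Cl2) to N-{(S)-1-[2-(4,5-dimethoxy-2-methylnaphthalen-1-yl)-3,5-dimethoxyphenyl]propan-2-yl}acetamide F3. Bischler–Napieralski cyclodehydration (POCl3, MeCN, reflux) should give (S)-5-(4,5-dimethoxy-2-methylnaphthalen-1-yl)-6,8-dimethoxy-1,3-dimethyl-3,4-dihydroisoquinoline F4. Trans-selective hydride delivery with LiAlH4/AlMe3 (THF, −78 °C) would come back to the route at 21.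

Step 4. The electrophile may attack the other ring at C5, para to the second methoxy group, or brominate twice. The fallback brominates at the naphthol stage, where the free hydroxyl makes its own ring far more nucleophilic than the anisole ring. It sets out from 7, which with NBS (MeCN, −20 °C) should give 4-bromo-8-methoxy-3-methylnaphthalen-1-ol F5 by para attack. O-Methylation (NaH, MeI, DMF) would come back to the route at 9.

**Further compounds**
F1 | step 8 | 1-bromo-2-iodo-3,5-dimethoxybenzene | COc1cc(OC)c(I)c(Br)c1
F2 | step 8 | 1-(2-bromo-4,6-dimethoxyphenyl)-4,5-dimethoxy-2-methylnaphthalene | COc1cc(OC)c(-c2c(C)cc(OC)c3c(OC)cccc23)c(Br)c1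
F3 | step 10 | N-{(S)-1-[2-(4,5-dimethoxy-2-methylnaphthalen-1-yl)-3,5-dimethoxyphenyl]propan-2-yl}acetamide | COc1cc(OC)c(-c2c(C)cc(OC)c3c(OC)cccc23)c(C[C@H](C)NC(C)=O)c1
F4 | step 10 | (S)-5-(4,5-dimethoxy-2-methylnaphthalen-1-yl)-6,8-dimethoxy-1,3-dimethyl-3,4-dihydroisoquinoline | COc1cc(OC)c2c(c1-c1c(C)cc(OC)c3c(OC)cccc13)C[C@H](C)N=C2C
F5 | step 4 | 4-bromo-8-methoxy-3-methylnaphthalen-1-ol | COc1cccc2c(Br)c(C)cc(O)c12
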